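**Assumption:** Germacrane numbering (C1–C15) is used for every intermediate. β is the ring face that carries the C7 isopropyl group and α is the opposite face. (+)-Nopinone, the ozonolysis product of (−)-β-pinene, is taken as the commercial chiral-pool material.

## Retrosynthetic overview
1. The target comes from nucleophilic epoxidation of 6β,8α-diacetoxygermacra-1(10),4-dien-14-al, and that enal comes from Pd/CO formylation of a C10 enol triflate.
2. The ten-membered ring comes from an anionic oxy-Cope rearrangement of a 1-vinyl-2-isopropenylcyclohexan-1-ol. It makes C2–C3, breaks C5–C10, and the enolate is trapped as the triflate.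
3. The divinyl carbinol comes from vinyl addition to C10=O and trans-diaxial opening of a 5,6-β-epoxide by an isopropenyl nucleophile, which places C6–O cis to the isopropyl group.
4. The β-epoxy-8α-hydroxy ketone comes from (R)-cryptone by a bromohydrin-derived epoxide, dehydrogenation and conjugate borylation/oxidation. (R)-Cryptone comes from (+)-nopinone, whose stereocentre becomes C7 and controls all the others.
5. Ring order: cyclohexane (unveiled from the pinane), then a temporary oxirane, then the cyclodecadiene by [3,3], then the final 1,10-oxirane.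

## Route

**Step 1**
Reactants: 1 (+)-nopinone
Product: 2 (R)-cryptone, (4R)-4-isopropylcyclohex-2-en-1-one (C10 ketone, C5=C6, C7 isopropyl)
Conditions: AlCl3 (2.5 equiv), CH2Cl2, 0 °C → rt
Reagents that add atoms: none
Why: This is a Lewis-acid cyclobutane ring-opening isomerisation in which the strained bond α to the carbonyl ionises to an aluminium enolate and a tertiary cation that collapse by hydride transfer to the enone, and the bridgehead that becomes C7 is never touched, so its configuration is kept.

**Step 2**
Reactants: 2 (R)-cryptone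
Product: 3 trans-cryptol, (1S,4R)-4-isopropylcyclohex-2-en-1-ol (10α-OH, trans to the 7β-isopropyl)
Conditions: NaBH4, CeCl3·7H2O, MeOH, −78 → 0 °C
Reagents that add atoms: none
Why: In this Luche 1,2-reduction, axial hydride delivery gives the pseudo-equatorial 10α-alcohol, which makes C5=C6 nucleophilic and is only a temporary centre that step 4 erases.

**Step 3**
Reactants: 3 trans-cryptol
Product: 5 β-epoxy alcohol, (1R,2S,5R,6S)-5-isopropyl-7-oxabicyclo[4.1.0]heptan-2-ol (5,6-β-epoxide cis to isopropyl, 10α-OH), via bromodiol 4 (not isolated)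
Conditions: NBS, acetone/H2O (4:1), 0 °C; then K2CO3, MeOH, 0 °C (one pot)
Reagents that add atoms: water, O (gives the epoxide oxygen); N-bromosuccinimide, O=C1CCC(=O)N1Br (its Br stays only in 4)
Why: In the bromohydrin formation the bromonium ion forms on the α-face anti to the isopropyl group and water opens it trans-diaxially (Fürst–Plattner) at C6, the carbon remote from the C10–OH dipole, and the 6β-alkoxide then displaces the 5α-bromide (intramolecular Williamson SN2) to give the epoxide cis to the isopropyl group.

**Step 4**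
Reactants: 5 β-epoxy alcohol
Product: 7 β-epoxy enone, (1S,5S,6S)-5-isopropyl-7-oxabicyclo[4.1.0]hept-3-en-2-one (C10=O, C8=C9), via β-epoxy ketone 6 (not isolated)
Conditions: IBX (3 equiv), 4-methoxypyridine N-oxide (3 equiv), DMSO, 25 °C
Reagents that add atoms: none
Why: IBX oxidises the alcohol and then dehydrogenates the ketone, and because the ketone can enolise only towards C9 the unsaturation appears regiospecifically at C8=C9 while the mild conditions spare the epoxide.

**Step 5**
Reactants: 7 β-epoxy enone
Product: 9 8α-hydroxy β-epoxy ketone, (1S,4R,5S,6S)-4-hydroxy-5-isopropyl-7-oxabicyclo[4.1.0]heptan-2-one, via 8α-pinacolboronate 8 (not isolated)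
Conditions: B2pin2 (1.1 equiv), CuCl/DPEphos/NaOt-Bu (3 mol % each), MeOH (2 equiv), THF, 0 °C; then 30 % H2O2, pH 7 phosphate buffer, 0 °C
Reagents that add atoms: hydrogen peroxide, OO (gives the C8 oxygen); bis(pinacolato)diboron, CC1(C)OB(OC1(C)C)B1OC(C)(C)C(C)(C)O1 (its boron stays only in 8)
Why: In this Cu(I)-catalysed conjugate borylation both the isopropyl group and the epoxide shield the β-face, so boron enters C8 from the α-face, and the stereoretentive C–B oxidation gives the 8α-alcohol trans to the isopropyl group.

**Step 6**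
Reactants: 9 8α-hydroxy β-epoxy ketone
Product: 10 vinyl carbinol, (1S,2S,4R,5S,6S)-2-ethenyl-5-isopropyl-7-oxabicyclo[4.1.0]heptane-2,4-diol (10β-OH, 10α-vinyl)
Conditions: CH2=CHMgBr (2.5 equiv), LaCl3·2LiCl (30 mol %), THF, −78 °C; aq NH4Cl
Reagents that add atoms: vinylmagnesium bromide, C=C[Mg]Br
Why: In this Grignard 1,2-addition the nucleophile attacks anti to the adjacent C5–O bond of the epoxy ketone (Felkin–Anh/Cornforth, α-face) and so sets C10 with the hydroxyl cis to the epoxide.

**Step 7**
Reactants: 10 vinyl carbinol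
Product: 11 triol, (1S,2R,3S,4S,5R)-1-ethenyl-4-isopropyl-2-(prop-1-en-2-yl)cyclohexane-1,3,5-triol (5α-isopropenyl, 6β-OH, 8α-OH, 10β-OH)
Conditions: CH2=C(CH3)MgBr (4 equiv), CuI (20 mol %), THF, −30 → 0 °C; aq NH4Cl
Reagents that add atoms: isopropenylmagnesium bromide, CC(=C)[Mg]Br
Why: In this Cu-catalysed SN2 epoxide opening the half-chair with isopropyl, 8-O and vinyl equatorial allows trans-diaxial (Fürst–Plattner) attack only at C5 from the α-face, which gives the axial 6β-alcohol cis to the isopropyl group and an isopropenyl group cis to the vinyl group.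

**Step 8**
Reactants: 11 triol
Product: 12 6,8-bis(triethylsilyl) ether of 11 (tertiary 10β-OH free)
Conditions: TESOTf (2.2 equiv), 2,6-lutidine, CH2Cl2, −78 °C
Reagents that add atoms: triethylsilyl triflate, CC[Si](CC)(CC)OS(=O)(=O)C(F)(F)F
Why: This is a chemoselective silylation in which the two secondary alcohols react at −78 °C while the tertiary allylic alcohol does not, leaving only the hydroxyl needed for the next step.

**Step 9 (key step)**
Reactants: 12 bis-TES carbinol
Product: 15 (1E,5E,7R,8S,9R)-8-isopropyl-5-methyl-7,9-bis(triethylsilyloxy)cyclodeca-1,5-dien-1-yl triflate (germacrane: C10–OTf, OTf trans to C2, 4E), via potassium alkoxide 13 (not isolated), via potassium enolate 14 (not isolated)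
Conditions: KHMDS (1.3 equiv), 18-crown-6 (1.5 equiv), THF, 0 → 25 °C; then Comins' reagent (1.3 equiv), −78 → 0 °C
Reagents that add atoms: N-(5-chloro-2-pyridyl)bis(trifluoromethanesulfonimide), Clc1ccc(nc1)N(S(=O)(=O)C(F)(F)F)S(=O)(=O)C(F)(F)F
Why: In this anionic oxy-Cope [3,3]-sigmatropic rearrangement the only low-energy chair (isopropyl, 8-OTES and vinyl equatorial; isopropenyl and O⁻ axial) holds the two alkenyl groups gauche, and they react through a chair transition state with C6 pseudo-equatorial and C9 pseudo-axial, so the new C2–C3 bond closes the ten-membered ring with a 4E alkene and a 1(10)-enolate having C2 cis to C9, which the triflimide traps regio- and geometry-specifically with C6, C7 and C8 untouched.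

**Step 10**
Reactants: 15 bis-TES dienyl triflate
Product: 17 (1E,5E,7R,8S,9R)-7,9-diacetoxy-8-isopropyl-5-methylcyclodeca-1,5-dien-1-yl triflate, via diol triflate 16 (not isolated)
Conditions: HF·pyridine, pyridine/THF, 0 °C → rt; then Ac2O, DMAP, rt (one pot)
Reagents that add atoms: acetic anhydride, CC(=O)OC(C)=O
Why: Fluoride desilylation followed by DMAP-catalysed acetylation changes only the O-substituents, and doing it before the aldehyde exists avoids lactol formation between 8-OH and C14.

**Step 11**
Reactants: 17 diacetoxy dienyl triflate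
Product: 18 (1E,5E,7R,8S,9R)-7,9-diacetoxy-8-isopropyl-5-methylcyclodeca-1,5-diene-1-carbaldehyde (6β,8α-diacetoxygermacra-1(10),4-dien-14-al, CHO trans to C2)
Conditions: Pd(PPh3)4 (5 mol %), LiCl (3 equiv), CO (1–3 atm), Bu3SnH (1.1 equiv, slow addition), THF, 50 °C
Reagents that add atoms: carbon monoxide, [C-]#[O+]
Why: In this Stille-type carbonylative formylation, oxidative addition into the vinyl C–OTf bond is far faster than ionisation of the hindered trisubstituted allylic acetate, and CO insertion followed by hydride transfer installs C14 with retention of alkene geometry.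

**Step 12**
Reactants: 18 dienal
Product: 19 target
Conditions: t-BuOOH (decane), Triton B (10 mol %), THF, 0 °C
Reagents that add atoms: tert-butyl hydroperoxide, CC(C)(C)OO
Why: In this Weitz–Scheffer epoxidation the peroxide anion attacks only the electron-poor C1=C10, adds to C1 on the outer face of the conformer that keeps the isopropyl group and both acetates pseudo-equatorial with C14 pointing to the β-face, and closes on the same face to give the oxirane with C2 cis to C9 (1R,10S), while C4=C5 and the acetates survive the catalytic base.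

## Compound list
1 | (+)-nopinone, (1R,5S)-6,6-dimethylbicyclo[3.1.1]heptan-2-one | CC1(C)[C@H]2CCC(=O)[C@@H]1C2 | starting material
2 | (R)-cryptone | CC(C)[C@H]1CCC(=O)C=C1 | intermediate
3 | trans-cryptol (1S,4R) | CC(C)[C@H]1CC[C@H](O)C=C1 | intermediate
4 | (1S,2S,3S,4R)-2-bromo-4-isopropylcyclohexane-1,3-diol | CC(C)[C@H]1CC[C@H](O)[C@H](Br)[C@H]1O | intermediate (not isolated)
5 | β-epoxy alcohol | CC(C)[C@H]1CC[C@H](O)[C@H]2O[C@@H]12 | intermediate
6 | β-epoxy ketone, (1S,5R,6S)-5-isopropyl-7-oxabicyclo[4.1.0]heptan-2-one | CC(C)[C@H]1CCC(=O)[C@H]2O[C@@H]12 | intermediate (not isolated)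
7 | β-epoxy enone | CC(C)[C@H]1C=CC(=O)[C@H]2O[C@@H]12 | intermediate
8 | 8α-pinacolboronate of the β-epoxy ketone | CC(C)[C@H]1[C@H](B2OC(C)(C)C(C)(C)O2)CC(=O)[C@H]3O[C@@H]13 | intermediate (not isolated)
9 | 8α-hydroxy β-epoxy ketone | CC(C)[C@H]1[C@H](O)CC(=O)[C@H]2O[C@@H]12 | intermediate
10 | vinyl carbinol (epoxy diol) | CC(C)[C@H]1[C@H](O)C[C@](O)(C=C)[C@H]2O[C@@H]12 | intermediate
11 | divinyl triol | CC(C)[C@H]1[C@H](O)C[C@](O)(C=C)[C@H](C(C)=C)[C@H]1O | intermediate
12 | bis-TES divinyl carbinol | CC(C)[C@H]1[C@H](O[Si](CC)(CC)CC)C[C@](O)(C=C)[C@H](C(C)=C)[C@H]1O[Si](CC)(CC)CC | intermediate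
13 | potassium alkoxide of 12 | [K+].CC(C)[C@H]1[C@H](O[Si](CC)(CC)CC)C[C@]([O-])(C=C)[C@H](C(C)=C)[C@H]1O[Si](CC)(CC)CC | intermediate (not isolated)
14 | potassium cyclodecadienolate | [K+].CC[Si](CC)(CC)O[C@@H]1/C=C(\C)CC/C=C(/[O-])C[C@@H](O[Si](CC)(CC)CC)[C@@H]1C(C)C | intermediate (not isolated)
15 | bis-TES dienyl triflate | CC[Si](CC)(CC)O[C@@H]1/C=C(\C)CC/C=C(/OS(=O)(=O)C(F)(F)F)C[C@@H](O[Si](CC)(CC)CC)[C@@H]1C(C)C | intermediate
16 | diol dienyl triflate | O[C@@H]1/C=C(\C)CC/C=C(/OS(=O)(=O)C(F)(F)F)C[C@@H](O)[C@@H]1C(C)C | intermediate (not isolated)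
17 | diacetoxy dienyl triflate | CC(=O)O[C@@H]1/C=C(\C)CC/C=C(/OS(=O)(=O)C(F)(F)F)C[C@@H](OC(C)=O)[C@@H]1C(C)C | intermediate
18 | 6β,8α-diacetoxygermacra-1(10),4-dien-14-al | CC(=O)O[C@@H]1/C=C(\C)CC/C=C(/C=O)C[C@@H](OC(C)=O)[C@@H]1C(C)C | intermediate
19 | target | CC(=O)O[C@@H]1/C=C(\C)CC[C@H]2O[C@@]2(C=O)C[C@@H](OC(C)=O)[C@@H]1C(C)C | target

## Step count
The route has 12 steps in total, and the longest linear sequence is 12 steps from 1.

## Three steps most likely to fail

**Step 7 (opening at C5, next to the fully substituted C10).** The SN2 reaction may be slow, and magnesium salts could trigger a 1,2-vinyl shift (semipinacol) instead. The fallback sets out from 10 and returns at 11. Lithium acetylide–ethylenediamine in DMSO is a slim nucleophile with no Lewis acid present. It opens the epoxide at C5 with the same trans-diaxial sense and gives the 5α-ethynyl triol F4. Zirconium-catalysed methylalumination (AlMe3 in excess, Cp2ZrCl2, then water) then builds the isopropenyl group on the terminal alkyne and delivers 11.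

**Step 12 (facial selectivity on the flexible ten-membered ring).** The wrong face, or a mixture of epoxides, is possible. The fallback sets out from 18 and returns at 19. Luche reduction gives the C14 allylic alcohol F5. A hydroxyl-directed, syn-stereospecific VO(acac)2/t-BuOOH epoxidation touches only the allylic-alcohol alkene and not the allylic-acetate alkene C4=C5, and gives the 1,10-epoxy alcohol F6. Dess–Martin oxidation of F6 gives 19.

**Step 3 (epoxide on the more hindered face through the bromohydrin).** Mixed bromonium faces, oxidation of the alcohol by NBS, or Payne migration under base could erode the yield. The fallback sets out from 2 and returns at 6, which step 4 then dehydrogenates to 7.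
- H2O2/NaOH (Weitz–Scheffer) gives the 5,6-α-epoxy ketone F1, anti to the isopropyl group.
- Catalytic HClO4 in aqueous THF opens F1 trans-diaxially at the β-carbon C6 and gives the 5α,6β-dihydroxy ketone F2.
- MsCl/pyridine reacts at the less hindered α-ketol hydroxyl and gives the 5α-mesylate F3.
- K2CO3 lets the 6β-oxygen displace the mesylate with inversion and gives 6.

## Further compounds
F1 | step 3 | 5,6-α-epoxy ketone (epoxide trans to isopropyl) | CC(C)[C@H]1CCC(=O)[C@@H]2O[C@H]12
F2 | step 3 | 5α,6β-dihydroxy-7β-isopropyl ketone | CC(C)[C@H]1CCC(=O)[C@H](O)[C@H]1O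
F3 | step 3 | 5α-mesyloxy-6β-hydroxy ketone | CC(C)[C@H]1CCC(=O)[C@H](OS(C)(=O)=O)[C@H]1O
F4 | step 7 | 5α-ethynyl triol | CC(C)[C@H]1[C@H](O)C[C@](O)(C=C)[C@H](C#C)[C@H]1O
F5 | step 12 | 6β,8α-diacetoxygermacra-1(10),4-dien-14-ol | CC(=O)O[C@@H]1/C=C(\C)CC/C=C(/CO)C[C@@H](OC(C)=O)[C@@H]1C(C)C
F6 | step 12 | 1,10-epoxy-14-alcohol | CC(=O)O[C@@H]1/C=C(\C)CC[C@H]2O[C@@]2(CO)C[C@@H](OC(C)=O)[C@@H]1C(C)C
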